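**Retrosynthetic overview**

1. Mollicellin A (20) ⇐ benzylic alcohol 19 (MnO2) ⇐ oxasilole-fused depsidone 18 (Tamao–Fleming). In 18 the ring-A carbon bound to silicon is the future C–OH and the Si–O–CH2 carbon is the future CHO.
2. 18 ⇐ triyne 17 by one Rh(I) [2+2+2]. The route rests on ring A carrying the diaryl-ether oxygen and the lactone carbonyl on neighbouring carbons. An ynol ether on O6 and a but-2-ynoate on O7 of the ring-B catechol (chromanone numbering) therefore deliver four ring-A carbons (C–OAr, C–CH2O, C–C(=O)O, C–CH3); a silicon-tethered ethyne delivers the last two (C–OH, C–H).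
3. 17 ⇐ catechol 5: O7 is allylated selectively, O6 becomes the ynol ether (copper coupling with dibromoalkene 8, then elimination), then allyl is exchanged for butynoate and TBS for the ethynyl(dimethyl)silyl tether.
4. 5 ⇐ orcinaldehyde 1: Dakin oxidation, then Friedel–Crafts/oxa-Michael annulation with 3,3-dimethylacrylic acid. Ring order: B (bought) → pyranone → ring A, the seven-membered lactone and a temporary oxasilole together.

Key step: step 11

Assumption: Mollicellin A has no stereocentre (the SMILES carries none), so no stereocontrol is needed and the route delivers the compound as given. Ring B is numbered as a chroman-4-one throughout: O1, C2(Me2), C3, C4(=O), C5(Me), C6(O), C7(O), C8(H).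

**Route**

Step 1
Reactants: 1 orcinaldehyde (2,4-dihydroxy-6-methylbenzaldehyde)
Product: 2 6-methylbenzene-1,2,4-triol (2,3,5-trihydroxytoluene)
Conditions: 30% H2O2, B(OH)3, cat. H2SO4, THF, rt, Ar; crude triol kept under Ar
Reagents that add atoms: hydrogen peroxide (OO)
Why: Dakin oxidation of an ortho/para-hydroxy-activated aldehyde (peroxide addition, aryl migration, formate hydrolysis) puts a hydroxyl exactly where the future diaryl-ether oxygen sits, and the acidic borate medium should keep the air-sensitive hydroxyquinol from autoxidising.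

Step 2
Reactants: 2 6-methylbenzene-1,2,4-triol; 3 3,3-dimethylacrylic acid
Product: 5 6,7-dihydroxy-2,2,5-trimethylchroman-4-one, via o-hydroxyaryl enone 4 (not isolated)
Conditions: BF3·OEt2 (neat), 70 °C, Ar
Reagents that add atoms: none
Why: Friedel–Crafts acylation followed by intramolecular oxa-Michael addition (chromanone annulation) should take the ring CH that lies between the methyl and a hydroxyl and para to a second hydroxyl, as C-acylation of orcinol and of hydroxyquinol does, and only the single ortho hydroxyl can then close the pyranone.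

Step 3
Reactants: 5 6,7-dihydroxy-2,2,5-trimethylchroman-4-one
Product: 6 6-hydroxy-2,2,5-trimethyl-7-(prop-2-en-1-yloxy)chroman-4-one
Conditions: allyl bromide (1.05 equiv), NaHCO3, cat. NaI, DMF, 40 °C
Reagents that add atoms: allyl bromide (C=CCBr)
Why: Williamson etherification under weak base should be selective because the C7 hydroxyl is para to the ketone, more acidic and unhindered (as in 4-O-alkylation of protocatechualdehyde), while the C6 hydroxyl is flanked by the methyl and the C7 oxygen.

Step 4
Reactants: 7 (tert-butyldimethylsilyloxy)acetaldehyde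
Product: 8 tert-butyl[(3,3-dibromoprop-2-en-1-yl)oxy]dimethylsilane
Conditions: CBr4 (2 equiv), PPh3 (4 equiv), CH2Cl2, 0 °C
Reagents that add atoms: carbon tetrabromide (BrC(Br)(Br)Br)
Why: Ramirez dibromo-olefination (first stage of the Corey–Fuchs sequence) converts an unhindered aldehyde into the 1,1-dibromoalkene, and the silyl ether is inert to the ylide.

Step 5
Reactants: 6 6-hydroxy-2,2,5-trimethyl-7-(prop-2-en-1-yloxy)chroman-4-one; 8 tert-butyl[(3,3-dibromoprop-2-en-1-yl)oxy]dimethylsilane (1.5 equiv)
Product: 10 6-{[3-(tert-butyldimethylsilyloxy)prop-1-yn-1-yl]oxy}-2,2,5-trimethyl-7-(prop-2-en-1-yloxy)chroman-4-one, via (Z)-bromo enol ether 9 (not isolated)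
Conditions: CuI (10 mol %), 2,2'-bipyridine (20 mol %), K3PO4, toluene, 110 °C; then t-BuOK (2 equiv), dioxane, 0 °C → rt
Reagents that add atoms: none
Why: Copper-catalysed Ullmann-type C–O coupling of a phenol with a 1,1-dibromoalkene should replace the bromine trans to the substituent, and anti-dehydrobromination of the resulting (Z)-bromo enol ether with tert-butoxide gives the aryl ynol ether, the excess of 8 suppressing ketene acetal formation.

Step 6
Reactants: 10 the allyl ether ynol ether from step 5
Product: 11 6-{[3-(tert-butyldimethylsilyloxy)prop-1-yn-1-yl]oxy}-7-hydroxy-2,2,5-trimethylchroman-4-one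
Conditions: Pd(PPh3)4 (5 mol %), N-methylaniline (2 equiv), THF, rt; used at once
Reagents that add atoms: none
Why: Tsuji–Trost deallylation ionises only the aryl allyl ether and passes the allyl group to the weakly basic amine, conditions that are neither acidic nor strongly basic and so should leave the ynol ether, the silyl ether and the ketone alone.

Step 7
Reactants: 11 the C7 phenol from step 6; 12 but-2-ynoic acid (1.5 equiv)
Product: 13 6-{[3-(tert-butyldimethylsilyloxy)prop-1-yn-1-yl]oxy}-2,2,5-trimethyl-4-oxochroman-7-yl but-2-ynoate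
Conditions: DCC (1.5 equiv), DMAP (5 mol %), CH2Cl2, −20 → 0 °C; acid pre-activated with DCC before 11 is added
Reagents that add atoms: none
Why: Steglich esterification of a phenol with an alkynoic acid is standard, and pre-activation keeps the free acid away from the acid-sensitive ynol ether while the low temperature limits DMAP addition to the ynoate.

Step 8
Reactants: 13 the butynoate TBS ether from step 7
Product: 14 6-[(3-hydroxyprop-1-yn-1-yl)oxy]-2,2,5-trimethyl-4-oxochroman-7-yl but-2-ynoate
Conditions: HF·pyridine, excess pyridine, THF, 0 °C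
Reagents that add atoms: none
Why: Buffered fluoride desilylation cleaves the primary TBS ether without the basic fluoride that would attack the aryl ynoate, and the pyridine buffer should be too weakly acidic to hydrate the aryl ynol ether.

Step 9
Reactants: 15 dichlorodimethylsilane (3 equiv)
Product: 16 chloro(ethynyl)dimethylsilane
Conditions: HC≡CMgBr (0.5 M in THF) added to 15, THF, −78 °C → rt; fractional distillation
Reagents that add atoms: ethynylmagnesium bromide (C#C[Mg]Br)
Why: Nucleophilic substitution at silicon by a Grignard reagent stops at mono-substitution when the dichlorosilane is in excess and the reagent is added inversely.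

Step 10
Reactants: 14 the propargylic alcohol from step 8; 16 chloro(ethynyl)dimethylsilane (1.3 equiv)
Product: 17 6-({3-[ethynyl(dimethyl)silyloxy]prop-1-yn-1-yl}oxy)-2,2,5-trimethyl-4-oxochroman-7-yl but-2-ynoate (the triyne)
Conditions: Et3N (1.5 equiv), CH2Cl2, 0 °C; filtration through Et3N-deactivated silica, used directly
Reagents that add atoms: none
Why: Silylation of a primary alcohol with a chlorosilane and a tertiary amine is fast at 0 °C, and the labile alkynylsilyl ether is made last so that it meets no further reagent before the cyclisation.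

Step 11
Reactants: 17 the triyne
Product: 18 oxasilole-fused depsidone (complete Mollicellin A skeleton; ring A fused to a 1,1-dimethyl-1,3-dihydro-2,1-benzoxasilole, Si on the future C–OH carbon, OCH2 on the future CHO carbon)
Conditions: [Rh(cod)2]BF4/rac-BINAP (10 mol %, activated with H2, then Ar), CH2Cl2, rt, syringe-pump addition of 17 (final 2 mM)
Reagents that add atoms: none
Why: Proposed new method: cationic Rh(I) should first couple the two alkynes of the 1,6-diyne unit (ArO–C≡C–CH2–O–Si–C≡CH) oxidatively to a rhodacyclopentadiene, the tethered but-2-ynoate then inserts and reductive elimination releases the benzene; the closest known reaction type is the Rh(I)-catalysed intramolecular [2+2+2] cyclotrimerisation of tethered triynes, known with silyl ether tethers, aryl ynol ethers and alkynoates but not with a catechol-borne ynoate/ynol ether pair that must close a seven-membered lactone. Ring A closes through all three new C–C bonds: ynoate Cα to the oxygen-bearing ynol carbon, the CH2O-bearing ynol carbon to the silicon-bearing carbon, and the ethyne CH to the methyl-bearing ynoate carbon. The five-membered oxasilole closes in the oxidative coupling through the C(CH2O)–C(Si) bond, and the seven-membered dioxepinone closes on insertion through the Cα–C(OAr) bond, the ortho catechol oxygens holding the electron-poor ynoate next to the electron-rich ynol ether. No stereocentre is formed. The step needs intramolecular over intermolecular alkyne coupling, which the two tethers, high dilution and slow addition should secure, and the ring-A substitution pattern cannot vary because every alkyne is tethered.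

Step 12
Reactants: 18 the oxasilole-fused depsidone
Product: 19 Mollicellin A alcohol (CH2OH in place of CHO; ring-A phenol free)
Conditions: 30% H2O2, KF, KHCO3, THF/MeOH, rt
Reagents that add atoms: hydrogen peroxide (OO)
Why: Tamao–Fleming oxidation of the alkoxy-activated aryl–silicon bond gives the phenol with retention of position and frees the benzylic alcohol, while the lactone carbonyl is shielded by its two ortho substituents and no aldehyde is yet present to undergo a Dakin reaction.

Step 13
Reactants: 19 Mollicellin A alcohol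
Product: 20 Mollicellin A
Conditions: activated MnO2, CH2Cl2, rt
Reagents that add atoms: none
Why: Manganese dioxide oxidises the benzylic alcohol selectively to the aldehyde, which is stabilised by the hydrogen bond to the ortho phenol and is not oxidised further.

**Compound list**

1 | orcinaldehyde (2,4-dihydroxy-6-methylbenzaldehyde) | Cc1cc(O)cc(O)c1C=O | starting material
2 | 6-methylbenzene-1,2,4-triol | Cc1cc(O)cc(O)c1O | intermediate
3 | 3,3-dimethylacrylic acid | CC(C)=CC(=O)O | starting material
4 | 3-methyl-1-(2,4,5-trihydroxy-6-methylphenyl)but-2-en-1-one (not isolated) | Cc1c(C(=O)C=C(C)C)c(O)cc(O)c1O | intermediate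
5 | 6,7-dihydroxy-2,2,5-trimethylchroman-4-one | Cc1c(O)c(O)cc2OC(C)(C)CC(=O)c12 | intermediate
6 | 6-hydroxy-2,2,5-trimethyl-7-(prop-2-en-1-yloxy)chroman-4-one | Cc1c(O)c(OCC=C)cc2OC(C)(C)CC(=O)c12 | intermediate
7 | (tert-butyldimethylsilyloxy)acetaldehyde | CC(C)(C)[Si](C)(C)OCC=O | starting material
8 | tert-butyl[(3,3-dibromoprop-2-en-1-yl)oxy]dimethylsilane | CC(C)(C)[Si](C)(C)OCC=C(Br)Br | intermediate
9 | 6-{[(Z)-1-bromo-3-(tert-butyldimethylsilyloxy)prop-1-en-1-yl]oxy}-2,2,5-trimethyl-7-(prop-2-en-1-yloxy)chroman-4-one (not isolated) | Cc1c(O/C(Br)=C/CO[Si](C)(C)C(C)(C)C)c(OCC=C)cc2OC(C)(C)CC(=O)c12 | intermediate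
10 | 6-{[3-(tert-butyldimethylsilyloxy)prop-1-yn-1-yl]oxy}-2,2,5-trimethyl-7-(prop-2-en-1-yloxy)chroman-4-one | Cc1c(OC#CCO[Si](C)(C)C(C)(C)C)c(OCC=C)cc2OC(C)(C)CC(=O)c12 | intermediate
11 | 6-{[3-(tert-butyldimethylsilyloxy)prop-1-yn-1-yl]oxy}-7-hydroxy-2,2,5-trimethylchroman-4-one | Cc1c(OC#CCO[Si](C)(C)C(C)(C)C)c(O)cc2OC(C)(C)CC(=O)c12 | intermediate
12 | but-2-ynoic acid | CC#CC(=O)O | starting material
13 | 6-{[3-(tert-butyldimethylsilyloxy)prop-1-yn-1-yl]oxy}-2,2,5-trimethyl-4-oxochroman-7-yl but-2-ynoate | Cc1c(OC#CCO[Si](C)(C)C(C)(C)C)c(OC(=O)C#CC)cc2OC(C)(C)CC(=O)c12 | intermediate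
14 | 6-[(3-hydroxyprop-1-yn-1-yl)oxy]-2,2,5-trimethyl-4-oxochroman-7-yl but-2-ynoate | Cc1c(OC#CCO)c(OC(=O)C#CC)cc2OC(C)(C)CC(=O)c12 | intermediate
15 | dichlorodimethylsilane | C[Si](C)(Cl)Cl | starting material
16 | chloro(ethynyl)dimethylsilane | C#C[Si](C)(C)Cl | intermediate
17 | 6-({3-[ethynyl(dimethyl)silyloxy]prop-1-yn-1-yl}oxy)-2,2,5-trimethyl-4-oxochroman-7-yl but-2-ynoate (triyne) | CC#CC(=O)Oc1cc2OC(C)(C)CC(=O)c2c(C)c1OC#CCO[Si](C)(C)C#C | intermediate
18 | oxasilole-fused depsidone | Cc1cc2c(CO[Si]2(C)C)c2c1C(=O)Oc1cc3c(c(C)c1O2)C(=O)CC(C)(C)O3 | intermediate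
19 | Mollicellin A alcohol (hydroxymethyl in place of formyl) | Cc1cc(O)c(CO)c2c1C(=O)Oc1cc3c(c(C)c1O2)C(=O)CC(C)(C)O3 | intermediate
20 | Mollicellin A | Cc1cc(O)c(C=O)c2c1C(=O)Oc1cc3c(c(C)c1O2)C(=O)CC(C)(C)O3 | target

**Step count**

Total: 13 steps. Longest linear sequence: 11 steps (1 → 20 through steps 1, 2, 3, 5, 6, 7, 8, 10, 11, 12, 13); steps 4 and 9 are side branches.

**Steps most likely to fail**

Step 11. The aryl ester must leave its preferred conformation to bring the ynoate within reach of the rhodacycle for seven-membered closure. If that insertion is slow, the rhodacycle from the silyl-tethered diyne unit would be diverted into intermolecular oligomerisation, and traces of acid from the cationic catalyst could hydrate the ynol ether or cleave the silyl ether.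

Fallback from 6 to 20 by classical depsidone assembly, all known chemistry. Ring A is bought as 2,6-difluoro-4-methylbenzaldehyde (Cc1cc(F)c(C=O)c(F)c1). Mono-substitution with sodium benzyloxide (BnOH, NaH, THF, 0 °C) should give 2-(benzyloxy)-6-fluoro-4-methylbenzaldehyde F1. Bromination para to the benzyloxy group (NBS, MeCN) should give 6-(benzyloxy)-3-bromo-2-fluoro-4-methylbenzaldehyde F2. Palladium-catalysed benzyloxycarbonylation (Pd(OAc)2, Xantphos, CO, BnOH, Et3N, toluene, 90 °C) should give benzyl 4-(benzyloxy)-2-fluoro-3-formyl-6-methylbenzoate F3, whose fluorine lies between the formyl and ester groups. SNAr with the C6 phenoxide of 6 (K2CO3, DMF, 70 °C) should then give the diaryl ether F4. Pd(PPh3)4/N-methylaniline removes the allyl group to give the C7 phenol F5. Hydrogenolysis (H2, Pd/C, EtOAc) removes both benzyl groups to give the seco acid F6. Carbodiimide lactonisation (EDC·HCl, DMAP, CH2Cl2, high dilution) closes the seven-membered lactone and arrives at 20.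

Step 5. The phenol has two ortho substituents, so copper coupling may be slow and ketene acetal formation may compete. In the elimination, tert-butoxide may open the pyranone by retro-oxa-Michael reaction or isomerise the allyl ether.

Fallback from 6 to 10 by the dichlorovinyl ether route. Trichloroethylene and K2CO3 in DMF at 70 °C should give the (E)-1,2-dichlorovinyl ether F7. The ketone is masked as the tert-butyldimethylsilyl enol ether F8 (TBSOTf, Et3N, CH2Cl2). n-BuLi (2.2 equiv, THF, −78 °C) converts the dichlorovinyl ether into the lithium aryloxyacetylide, which is trapped with paraformaldehyde to give the propargylic alcohol F9. Buffered fluoride (TBAF, AcOH, THF, −20 °C) releases the ketone to give the keto alcohol F10. TBSCl/imidazole silylates the primary alcohol and returns to 10.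

Step 2. Acylation may also take the ring position between the two meta-related hydroxyls, giving regioisomeric chromanones, and the free triol may oxidise before it reacts.

Fallback from 2 to 5 through methyl ethers, which close the position between two methoxy groups sterically. Exhaustive methylation (Me2SO4, K2CO3, acetone) gives 1,2,5-trimethoxy-3-methylbenzene F11. Friedel–Crafts acylation with 3,3-dimethylacryloyl chloride and AlCl3 (CH2Cl2, 0 °C → rt) should give 3-methyl-1-(2,4,5-trimethoxy-6-methylphenyl)but-2-en-1-one F12. The excess Lewis acid cleaves the methoxy group ortho to the ketone to give 1-(2-hydroxy-4,5-dimethoxy-6-methylphenyl)-3-methylbut-2-en-1-one F13. K2CO3 in MeOH closes 6,7-dimethoxy-2,2,5-trimethylchroman-4-one F14 by oxa-Michael addition. BBr3 (CH2Cl2, −78 → 0 °C) frees the catechol 5.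

**Further compounds**

F1 | step 11 | 2-(benzyloxy)-6-fluoro-4-methylbenzaldehyde | Cc1cc(F)c(C=O)c(OCc2ccccc2)c1
F2 | step 11 | 6-(benzyloxy)-3-bromo-2-fluoro-4-methylbenzaldehyde | Cc1cc(OCc2ccccc2)c(C=O)c(F)c1Br
F3 | step 11 | benzyl 4-(benzyloxy)-2-fluoro-3-formyl-6-methylbenzoate | Cc1cc(OCc2ccccc2)c(C=O)c(F)c1C(=O)OCc1ccccc1
F4 | step 11 | diaryl ether: benzyl 4-(benzyloxy)-3-formyl-6-methyl-2-{[2,2,5-trimethyl-4-oxo-7-(prop-2-en-1-yloxy)chroman-6-yl]oxy}benzoate | Cc1cc(OCc2ccccc2)c(C=O)c(Oc2c(C)c3c(cc2OCC=C)OC(C)(C)CC3=O)c1C(=O)OCc1ccccc1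
F5 | step 11 | C7 phenol: benzyl 4-(benzyloxy)-3-formyl-2-[(7-hydroxy-2,2,5-trimethyl-4-oxochroman-6-yl)oxy]-6-methylbenzoate | Cc1cc(OCc2ccccc2)c(C=O)c(Oc2c(C)c3c(cc2O)OC(C)(C)CC3=O)c1C(=O)OCc1ccccc1
F6 | step 11 | seco acid: 3-formyl-4-hydroxy-2-[(7-hydroxy-2,2,5-trimethyl-4-oxochroman-6-yl)oxy]-6-methylbenzoic acid | Cc1cc(O)c(C=O)c(Oc2c(C)c3c(cc2O)OC(C)(C)CC3=O)c1C(=O)O
F7 | step 5 | 6-{[(E)-1,2-dichloroethenyl]oxy}-2,2,5-trimethyl-7-(prop-2-en-1-yloxy)chroman-4-one | Cc1c(O/C(Cl)=C\Cl)c(OCC=C)cc2OC(C)(C)CC(=O)c12
F8 | step 5 | tert-butyl({6-{[(E)-1,2-dichloroethenyl]oxy}-2,2,5-trimethyl-7-(prop-2-en-1-yloxy)-2H-chromen-4-yl}oxy)dimethylsilane | Cc1c(O/C(Cl)=C\Cl)c(OCC=C)cc2OC(C)(C)C=C(O[Si](C)(C)C(C)(C)C)c12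
F9 | step 5 | 3-{[4-(tert-butyldimethylsilyloxy)-2,2,5-trimethyl-7-(prop-2-en-1-yloxy)-2H-chromen-6-yl]oxy}prop-2-yn-1-ol | Cc1c(OC#CCO)c(OCC=C)cc2OC(C)(C)C=C(O[Si](C)(C)C(C)(C)C)c12
F10 | step 5 | 6-[(3-hydroxyprop-1-yn-1-yl)oxy]-2,2,5-trimethyl-7-(prop-2-en-1-yloxy)chroman-4-one | Cc1c(OC#CCO)c(OCC=C)cc2OC(C)(C)CC(=O)c12
F11 | step 2 | 1,2,5-trimethoxy-3-methylbenzene | Cc1cc(OC)cc(OC)c1OC
F12 | step 2 | 3-methyl-1-(2,4,5-trimethoxy-6-methylphenyl)but-2-en-1-one | Cc1c(C(=O)C=C(C)C)c(OC)cc(OC)c1OC
F13 | step 2 | 1-(2-hydroxy-4,5-dimethoxy-6-methylphenyl)-3-methylbut-2-en-1-one | Cc1c(C(=O)C=C(C)C)c(O)cc(OC)c1OC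
F14 | step 2 | 6,7-dimethoxy-2,2,5-trimethylchroman-4-one | Cc1c(OC)c(OC)cc2OC(C)(C)CC(=O)c12
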